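**Plan**
- Retrosynthesis: the 5-O-methyl group and the three benzyl ethers are removed last. The 3-OMe is traced back through the trans-3-hydroxy ketone to a C3-unsubstituted flavanone. The C2–C3 bond of ring C is then cut to an aryl diazomethyl ketone whose O1 carries the ring-B benzyl group, and the O1–CH2 ether bond is cut to a ring-A salicylaldehyde and a ring-B benzyl alcohol.
- Forward: ring A (from syringaldehyde) and ring B (from 2,3-dihydroxy-4-methoxybenzaldehyde) are joined through O1 by Mitsunobu etherification. The aldehyde is taken to the diazoketone, and ring C is closed last by forming C2–C3.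
- Enabling feature: C2 is benzylic, bonded to O1, and is the sixth atom of the chain C3–C4–C4a–C8a–O1–C2. Its C–H bond is therefore activated and within reach of a rhodium carbene at C3 for a six-membered ring closure.
- Stereochemistry: C2 is set in the C–H insertion by the chiral carboxylate ligands of Rh2(PTTL)4. The flavanone is 2S; the descriptor becomes 2R once C3 bears oxygen, with no change in space. C3 is set trans to the aryl group by substrate-controlled Rubottom oxidation.

Key step: step 9

Assumption: the Rh2(PTTL)4 enantiomer is taken to be the one that selects the benzylic hydrogen leading to the 2S flavanone.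

**Route**

Step 1
Reactants: 1 2,3-dihydroxy-4-methoxybenzaldehyde
Product: 2 2,3-bis(benzyloxy)-4-methoxybenzaldehyde
Conditions: BnBr, K2CO3, DMF, 60 °C
Reagents that add atoms: benzyl bromide, BrCc1ccccc1
Why: Williamson etherification: K2CO3 in warm DMF ionises both phenols, including the one hydrogen-bonded to the aldehyde, and the phenoxides displace bromide while the aldehyde is untouched.

Step 2
Reactants: 2 2,3-bis(benzyloxy)-4-methoxybenzaldehyde
Product: 3 [2,3-bis(benzyloxy)-4-methoxyphenyl]methanol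
Conditions: NaBH4, MeOH–THF, 0 °C
Reagents that add atoms: none
Why: Borohydride reduction of an aryl aldehyde to the primary benzylic alcohol is chemoselective and leaves the aryl ethers alone.

Step 3
Reactants: 4 syringaldehyde (4-hydroxy-3,5-dimethoxybenzaldehyde)
Product: 5 4-(benzyloxy)-3,5-dimethoxybenzaldehyde
Conditions: BnBr, K2CO3, DMF, 60 °C
Reagents that add atoms: benzyl bromide, BrCc1ccccc1
Why: Williamson etherification: the hindered phenoxide between two methoxy groups is still benzylated in warm DMF, which marks the future 6-oxygen as different from the two methyl ethers.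

Step 4
Reactants: 5 4-(benzyloxy)-3,5-dimethoxybenzaldehyde
Product: 7 4-(benzyloxy)-3,5-dimethoxyphenol, via aryl formate 6 (not isolated)
Conditions: mCPBA, CH2Cl2, 0 °C → rt; then K2CO3, MeOH, rt
Reagents that add atoms: 3-chloroperoxybenzoic acid (mCPBA), OOC(=O)c1cccc(Cl)c1
Why: Baeyer–Villiger (Dakin-type) oxidation: in the peracid adduct the electron-rich aryl group migrates in preference to hydride to give the aryl formate, which mild methanolysis converts to the phenol without touching the benzyl ether.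

Step 5
Reactants: 7 4-(benzyloxy)-3,5-dimethoxyphenol
Product: 8 3-(benzyloxy)-6-hydroxy-2,4-dimethoxybenzaldehyde
Conditions: MgCl2, Et3N, (CH2O)n, MeCN, reflux; aq. HCl work-up
Reagents that add atoms: paraformaldehyde (as formaldehyde), C=O
Why: Magnesium-mediated ortho-formylation (Casnati–Skattebøl): the magnesium phenoxide delivers formaldehyde to the ortho carbon and a second formaldehyde oxidises the benzylic alkoxide; the para position is blocked and the two ortho positions are equivalent, so a single aldehyde should form.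

Step 6
Reactants: 8 3-(benzyloxy)-6-hydroxy-2,4-dimethoxybenzaldehyde; 3 [2,3-bis(benzyloxy)-4-methoxyphenyl]methanol
Product: 9 3-(benzyloxy)-6-{[2,3-bis(benzyloxy)-4-methoxyphenyl]methoxy}-2,4-dimethoxybenzaldehyde
Conditions: PPh3, DIAD, THF, 0 °C → rt
Reagents that add atoms: none
Why: Mitsunobu etherification: the acidic salicylaldehyde phenol is alkylated by the primary benzylic alcohol through its alkoxyphosphonium ion, joining rings A and B through the future O1–C2 bond without isolating an unstable electron-rich benzyl halide.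

Step 7
Reactants: 9 3-(benzyloxy)-6-{[2,3-bis(benzyloxy)-4-methoxyphenyl]methoxy}-2,4-dimethoxybenzaldehyde
Product: 10 3-(benzyloxy)-6-{[2,3-bis(benzyloxy)-4-methoxyphenyl]methoxy}-2,4-dimethoxybenzoic acid
Conditions: NaClO2, NaH2PO4, 2-methyl-2-butene, t-BuOH–THF–H2O, rt
Reagents that add atoms: sodium chlorite, [Na+].[O-]Cl=O
Why: Pinnick oxidation: buffered chlorite converts the hindered aldehyde to the acid near pH 4, where the acid-sensitive trioxygenated benzyl ether survives, and 2-methyl-2-butene traps HOCl before it can chlorinate the electron-rich rings.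

Step 8
Reactants: 10 3-(benzyloxy)-6-{[2,3-bis(benzyloxy)-4-methoxyphenyl]methoxy}-2,4-dimethoxybenzoic acid
Product: 12 2-diazo-1-[3-(benzyloxy)-6-{[2,3-bis(benzyloxy)-4-methoxyphenyl]methoxy}-2,4-dimethoxyphenyl]ethan-1-one, via acid chloride 11 (not isolated)
Conditions: 1-chloro-N,N,2-trimethylprop-1-en-1-amine, CH2Cl2, 0 °C → rt; then Me3SiCHN2, MeCN–THF, 0 °C → rt
Reagents that add atoms: (trimethylsilyl)diazomethane, C[Si](C)(C)C=[N+]=[N-]
Why: The α-chloroenamine forms the acid chloride without releasing HCl, so the acid-labile benzylic ether is kept, and acylation of (trimethylsilyl)diazomethane with loss of Me3SiCl (the acylation half of the Arndt–Eistert sequence) gives the diazomethyl ketone.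

Step 9
Reactants: 12 2-diazo-1-[3-(benzyloxy)-6-{[2,3-bis(benzyloxy)-4-methoxyphenyl]methoxy}-2,4-dimethoxyphenyl]ethan-1-one
Product: 13 (2S)-6-(benzyloxy)-2-[2,3-bis(benzyloxy)-4-methoxyphenyl]-5,7-dimethoxy-2,3-dihydro-4H-chromen-4-one
Conditions: Rh2(PTTL)4 (2 mol %, using the enantiomer that gives 2S; PTTL = N-phthaloyl-tert-leucinate), 4 Å MS, CH2Cl2, slow addition of 12, 0 °C → rt
Reagents that add atoms: none
Why: Intramolecular rhodium-carbene C–H insertion: the dirhodium tetracarboxylate (divalent rhodium) expels N2 from 12 to give an electrophilic carbene at C3, which inserts in a concerted, hydride-transfer-like three-centre step into a C–H bond of the O1–CH2–aryl group and so forms C2–C3. The closest known reaction is the dirhodium-carboxylate-catalysed cyclisation of 2-alkoxyaryl diazomethyl ketones to chroman-4-ones, including enantioselective versions with chiral carboxylates. Ring C closes as a six-membered ring by 1,6-insertion through a six-membered transition state (carbene carbon, C4, C4a, C8a, O1, C2); no C–H bond is placed for a five-membered closure. The C2 stereocentre is set by the chiral N-phthaloyl-tert-leucinate ligands, which distinguish the two enantiotopic benzylic hydrogens (catalyst control, 2S expected). The step needs chemoselectivity over oxonium-ylide formation at O1 with [1,2]-benzyl shift and over insertion into the 5-methoxy group: the target C–H bond is secondary, alpha to oxygen and benzylic to a very electron-rich ring, hence far more hydridic than the primary OCH3 bonds, and an electrophilic carboxylate catalyst in a non-coordinating solvent with slow addition favours insertion over ylide chemistry and carbene dimerisation.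

Step 10
Reactants: 13 (2S)-6-(benzyloxy)-2-[2,3-bis(benzyloxy)-4-methoxyphenyl]-5,7-dimethoxy-2,3-dihydro-4H-chromen-4-one
Product: 14 {[(2S)-6-(benzyloxy)-2-[2,3-bis(benzyloxy)-4-methoxyphenyl]-5,7-dimethoxy-2H-chromen-4-yl]oxy}trimethylsilane
Conditions: LiN(SiMe3)2, Me3SiCl, THF, −78 °C; non-aqueous work-up, used crude
Reagents that add atoms: chlorotrimethylsilane, C[Si](C)(C)Cl
Why: Kinetic enolisation with in situ silylation: the amide base removes a C3 proton at −78 °C and Me3SiCl already present traps the enolate before retro-oxa-Michael opening of ring C can erase the C2 stereocentre.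

Step 11
Reactants: 14 {[(2S)-6-(benzyloxy)-2-[2,3-bis(benzyloxy)-4-methoxyphenyl]-5,7-dimethoxy-2H-chromen-4-yl]oxy}trimethylsilane
Product: 16 (2R,3R)-6-(benzyloxy)-2-[2,3-bis(benzyloxy)-4-methoxyphenyl]-3-hydroxy-5,7-dimethoxy-2,3-dihydro-4H-chromen-4-one, via silyloxy epoxide 15 (not isolated)
Conditions: dimethyldioxirane (acetone solution), CH2Cl2, −40 → 0 °C; then aq. citric acid, THF, 0 °C
Reagents that add atoms: dimethyldioxirane, CC1(C)OO1
Why: Rubottom oxidation: dimethyldioxirane epoxidises the electron-rich enol ether under neutral conditions on the face anti to the C2 aryl group, and mild acid collapses the silyloxy epoxide to the α-hydroxy ketone, so the C3 hydroxyl is set trans to the aryl group (3R) by substrate control.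

Step 12
Reactants: 16 (2R,3R)-6-(benzyloxy)-2-[2,3-bis(benzyloxy)-4-methoxyphenyl]-3-hydroxy-5,7-dimethoxy-2,3-dihydro-4H-chromen-4-one
Product: 17 (2R,3R)-6-(benzyloxy)-2-[2,3-bis(benzyloxy)-4-methoxyphenyl]-3,5,7-trimethoxy-2,3-dihydro-4H-chromen-4-one
Conditions: Ag2O, MeI, 4 Å MS, CH2Cl2, rt, dark
Reagents that add atoms: iodomethane, CI
Why: Purdie methylation: Ag2O activates iodomethane and takes up HI under nearly neutral conditions, so the secondary α-ketol is O-methylated without enolisation at C3 or base-induced opening of ring C.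

Step 13
Reactants: 17 (2R,3R)-6-(benzyloxy)-2-[2,3-bis(benzyloxy)-4-methoxyphenyl]-3,5,7-trimethoxy-2,3-dihydro-4H-chromen-4-one
Product: 18 (2R,3R)-2-(2,3-dihydroxy-4-methoxyphenyl)-6-hydroxy-3,5,7-trimethoxy-2,3-dihydro-4H-chromen-4-one
Conditions: H2 (1 atm), Pd/C, EtOAc–MeOH, rt
Reagents that add atoms: none
Why: Catalytic hydrogenolysis cleaves the three aryl benzyl ethers under neutral conditions at 1 atm, where the cyclic benzylic C2–O1 bond, the ketone and the methyl ethers are expected to survive.

Step 14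
Reactants: 18 (2R,3R)-2-(2,3-dihydroxy-4-methoxyphenyl)-6-hydroxy-3,5,7-trimethoxy-2,3-dihydro-4H-chromen-4-one
Product: 19 (2R,3R)-2-(2,3-dihydroxy-4-methoxyphenyl)-5,6-dihydroxy-3,7-dimethoxy-2,3-dihydro-4H-chromen-4-one
Conditions: BCl3, CH2Cl2, −78 → 0 °C; then MeOH, H2O
Reagents that add atoms: none
Why: Chelation-controlled Lewis-acid demethylation: boron bound between the C4 carbonyl and the peri 5-methoxy oxygen activates only that methyl group towards chloride attack, while the 7-, 4'- and 3-methyl ethers lack such a six-membered chelate and both stereocentres are untouched.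

**Compound list**
1 | 2,3-dihydroxy-4-methoxybenzaldehyde | COc1ccc(C=O)c(O)c1O | starting material
2 | 2,3-bis(benzyloxy)-4-methoxybenzaldehyde | COc1ccc(C=O)c(OCc2ccccc2)c1OCc1ccccc1 | intermediate
3 | [2,3-bis(benzyloxy)-4-methoxyphenyl]methanol | COc1ccc(CO)c(OCc2ccccc2)c1OCc1ccccc1 | intermediate
4 | syringaldehyde (4-hydroxy-3,5-dimethoxybenzaldehyde) | COc1cc(C=O)cc(OC)c1O | starting material
5 | 4-(benzyloxy)-3,5-dimethoxybenzaldehyde | COc1cc(C=O)cc(OC)c1OCc1ccccc1 | intermediate
6 | 4-(benzyloxy)-3,5-dimethoxyphenyl formate | COc1cc(OC=O)cc(OC)c1OCc1ccccc1 | intermediate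
7 | 4-(benzyloxy)-3,5-dimethoxyphenol | COc1cc(O)cc(OC)c1OCc1ccccc1 | intermediate
8 | 3-(benzyloxy)-6-hydroxy-2,4-dimethoxybenzaldehyde | COc1cc(O)c(C=O)c(OC)c1OCc1ccccc1 | intermediate
9 | 3-(benzyloxy)-6-{[2,3-bis(benzyloxy)-4-methoxyphenyl]methoxy}-2,4-dimethoxybenzaldehyde | COc1ccc(COc2cc(OC)c(OCc3ccccc3)c(OC)c2C=O)c(OCc2ccccc2)c1OCc1ccccc1 | intermediate
10 | 3-(benzyloxy)-6-{[2,3-bis(benzyloxy)-4-methoxyphenyl]methoxy}-2,4-dimethoxybenzoic acid | COc1ccc(COc2cc(OC)c(OCc3ccccc3)c(OC)c2C(=O)O)c(OCc2ccccc2)c1OCc1ccccc1 | intermediate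
11 | 3-(benzyloxy)-6-{[2,3-bis(benzyloxy)-4-methoxyphenyl]methoxy}-2,4-dimethoxybenzoyl chloride | COc1ccc(COc2cc(OC)c(OCc3ccccc3)c(OC)c2C(Cl)=O)c(OCc2ccccc2)c1OCc1ccccc1 | intermediate
12 | 2-diazo-1-[3-(benzyloxy)-6-{[2,3-bis(benzyloxy)-4-methoxyphenyl]methoxy}-2,4-dimethoxyphenyl]ethan-1-one | COc1ccc(COc2cc(OC)c(OCc3ccccc3)c(OC)c2C(=O)C=[N+]=[N-])c(OCc2ccccc2)c1OCc1ccccc1 | intermediate
13 | (2S)-6-(benzyloxy)-2-[2,3-bis(benzyloxy)-4-methoxyphenyl]-5,7-dimethoxy-2,3-dihydro-4H-chromen-4-one | COc1ccc([C@H]2Oc3cc(OC)c(OCc4ccccc4)c(OC)c3C(=O)C2)c(OCc2ccccc2)c1OCc1ccccc1 | intermediate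
14 | {[(2S)-6-(benzyloxy)-2-[2,3-bis(benzyloxy)-4-methoxyphenyl]-5,7-dimethoxy-2H-chromen-4-yl]oxy}trimethylsilane | COc1ccc([C@H]2Oc3cc(OC)c(OCc4ccccc4)c(OC)c3C(O[Si](C)(C)C)=C2)c(OCc2ccccc2)c1OCc1ccccc1 | intermediate
15 | (2R,3R,4R)-6-(benzyloxy)-2-[2,3-bis(benzyloxy)-4-methoxyphenyl]-3,4-epoxy-5,7-dimethoxy-4-(trimethylsilyloxy)chromane, epoxide oxygen anti to the C2 aryl group | COc1ccc([C@H]2Oc3cc(OC)c(OCc4ccccc4)c(OC)c3[C@]5(O[Si](C)(C)C)O[C@H]25)c(OCc2ccccc2)c1OCc1ccccc1 | intermediate
16 | (2R,3R)-6-(benzyloxy)-2-[2,3-bis(benzyloxy)-4-methoxyphenyl]-3-hydroxy-5,7-dimethoxy-2,3-dihydro-4H-chromen-4-one | COc1ccc([C@H]2Oc3cc(OC)c(OCc4ccccc4)c(OC)c3C(=O)[C@@H]2O)c(OCc2ccccc2)c1OCc1ccccc1 | intermediate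
17 | (2R,3R)-6-(benzyloxy)-2-[2,3-bis(benzyloxy)-4-methoxyphenyl]-3,5,7-trimethoxy-2,3-dihydro-4H-chromen-4-one | COc1ccc([C@H]2Oc3cc(OC)c(OCc4ccccc4)c(OC)c3C(=O)[C@@H]2OC)c(OCc2ccccc2)c1OCc1ccccc1 | intermediate
18 | (2R,3R)-2-(2,3-dihydroxy-4-methoxyphenyl)-6-hydroxy-3,5,7-trimethoxy-2,3-dihydro-4H-chromen-4-one | COc1ccc([C@H]2Oc3cc(OC)c(O)c(OC)c3C(=O)[C@@H]2OC)c(O)c1O | intermediate
19 | (2R,3R)-2-(2,3-dihydroxy-4-methoxyphenyl)-5,6-dihydroxy-3,7-dimethoxy-2,3-dihydro-4H-chromen-4-one | COc1ccc([C@H]2Oc3cc(OC)c(O)c(O)c3C(=O)[C@@H]2OC)c(O)c1O | target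

**Totals**
Total step count: 14.
Longest linear sequence: 12 steps (steps 3 to 14, from syringaldehyde).

**Steps most likely to fail**

1. Step 9. The carbene may be diverted into oxonium-ylide formation at O1 followed by a [1,2]-benzyl shift, or may insert into a methyl C–H bond of the 5-methoxy group. The discrimination between the two enantiotopic benzylic hydrogens may also be too low for a carbene with a single acceptor group. The fallback builds ring C from a chalcone epoxide; it sets out from 8 and 2 and comes back at 16, so it also replaces steps 10 and 11.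
 - Phenol 8 is capped with chloromethyl methyl ether and N,N-diisopropylethylamine to give 3-(benzyloxy)-2,4-dimethoxy-6-(methoxymethoxy)benzaldehyde F1.
 - MeMgBr converts it to 1-[3-(benzyloxy)-2,4-dimethoxy-6-(methoxymethoxy)phenyl]ethan-1-ol F2, and Dess–Martin oxidation gives 1-[3-(benzyloxy)-2,4-dimethoxy-6-(methoxymethoxy)phenyl]ethan-1-one F3.
 - Claisen–Schmidt condensation of F3 with aldehyde 2 (KOH, EtOH) should give (2E)-1-[3-(benzyloxy)-2,4-dimethoxy-6-(methoxymethoxy)phenyl]-3-[2,3-bis(benzyloxy)-4-methoxyphenyl]prop-2-en-1-one F4.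
 - Julia–Colonna epoxidation (poly-L-leucine, urea–H2O2, DBU, THF) is expected to give [3-(benzyloxy)-2,4-dimethoxy-6-(methoxymethoxy)phenyl]{(2R,3S)-3-[2,3-bis(benzyloxy)-4-methoxyphenyl]oxiran-2-yl}methanone F5.
 - HCl in MeOH–THF removes the methoxymethyl group to give [3-(benzyloxy)-6-hydroxy-2,4-dimethoxyphenyl]{(2R,3S)-3-[2,3-bis(benzyloxy)-4-methoxyphenyl]oxiran-2-yl}methanone F6. Its phenol opens the epoxide at the benzylic carbon with inversion and closes ring C to the trans-3-hydroxy ketone 16.

2. Step 14. Demethylation may go beyond the 5-position: the aryloxyboron groups formed from the free phenols can direct BCl3 onto the neighbouring 7- and 4'-methoxy groups, and the 3-methoxy group can be reached through the carbonyl. The Lewis acid may also ionise the C2–O1 bond next to the electron-rich ring B and epimerise C2. The fallback reverses the order of the two deprotections, so that the chelation-directed demethylation runs while all other phenols are still benzyl-capped; it sets out from 17 and comes back at 19.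
 - MgI2·OEt2 in toluene–Et2O at about 60 °C is chelated only between the C4 carbonyl and the 5-methoxy oxygen and should give (2R,3R)-6-(benzyloxy)-2-[2,3-bis(benzyloxy)-4-methoxyphenyl]-5-hydroxy-3,7-dimethoxy-2,3-dihydro-4H-chromen-4-one F7.
 - Hydrogenolysis of F7 (H2, Pd/C, EtOAc–MeOH) then gives 19 directly.

3. Step 11. The dioxirane may attack the enol ether with too little facial bias, may oxidise the electron-rich rings or benzylic positions, or the labile trimethylsilyl enol ether may hydrolyse back to the ketone before it is oxidised. The fallback is a direct enolate hydroxylation that avoids the silyl enol ether, the dioxirane and the acid step; it sets out from 13 and comes back at 16, replacing steps 10 and 11.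
 - Ketone 13 is deprotonated with KN(SiMe3)2 in THF at −78 °C, and the enolate is oxidised at once with 3-phenyl-2-(phenylsulfonyl)oxaziridine.
 - The oxidant is expected to approach anti to the C2 aryl group and give the trans-3-hydroxy ketone 16; no new isolated compound arises (F0).

Further compounds
F1 | step 9 | 3-(benzyloxy)-2,4-dimethoxy-6-(methoxymethoxy)benzaldehyde | COCOc1cc(OC)c(OCc2ccccc2)c(OC)c1C=O
F2 | step 9 | 1-[3-(benzyloxy)-2,4-dimethoxy-6-(methoxymethoxy)phenyl]ethan-1-ol (racemic) | COCOc1cc(OC)c(OCc2ccccc2)c(OC)c1C(C)O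
F3 | step 9 | 1-[3-(benzyloxy)-2,4-dimethoxy-6-(methoxymethoxy)phenyl]ethan-1-one | COCOc1cc(OC)c(OCc2ccccc2)c(OC)c1C(C)=O
F4 | step 9 | (2E)-1-[3-(benzyloxy)-2,4-dimethoxy-6-(methoxymethoxy)phenyl]-3-[2,3-bis(benzyloxy)-4-methoxyphenyl]prop-2-en-1-one | COCOc1cc(OC)c(OCc2ccccc2)c(OC)c1C(=O)/C=C/c1ccc(OC)c(OCc2ccccc2)c1OCc1ccccc1
F5 | step 9 | [3-(benzyloxy)-2,4-dimethoxy-6-(methoxymethoxy)phenyl]{(2R,3S)-3-[2,3-bis(benzyloxy)-4-methoxyphenyl]oxiran-2-yl}methanone | COCOc1cc(OC)c(OCc2ccccc2)c(OC)c1C(=O)[C@H]1[C@H](c2ccc(OC)c(OCc3ccccc3)c2OCc2ccccc2)O1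
F6 | step 9 | [3-(benzyloxy)-6-hydroxy-2,4-dimethoxyphenyl]{(2R,3S)-3-[2,3-bis(benzyloxy)-4-methoxyphenyl]oxiran-2-yl}methanone | Oc1cc(OC)c(OCc2ccccc2)c(OC)c1C(=O)[C@H]1[C@H](c2ccc(OC)c(OCc3ccccc3)c2OCc2ccccc2)O1
F7 | step 14 | (2R,3R)-6-(benzyloxy)-2-[2,3-bis(benzyloxy)-4-methoxyphenyl]-5-hydroxy-3,7-dimethoxy-2,3-dihydro-4H-chromen-4-one | COc1ccc([C@H]2Oc3cc(OC)c(OCc4ccccc4)c(O)c3C(=O)[C@@H]2OC)c(OCc2ccccc2)c1OCc1ccccc1
F0 | step 11 | none | none
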